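**Strategy.** The epoxy-ketone ring is treated as a latent 2-methylcyclohex-2-enone (ring atoms C1 = ketone, C2 = methyl-bearing carbon, C3, C4, C5 = side-chain carbon, C6 = ester carbon). Its C2=C3 bond is an aldol-condensation retron and its C4–C5 bond a conjugate-addition retron of the C1 ketone, so C3–C4 is an acetaldehyde enolate equivalent. The key step adds an (E)-2-ethoxyvinylboronate to an acyclic (E)-enone under rhodium/BINAP catalysis and, in the same flask, hydrolyses the enol ether and closes the ring by aldol condensation, forming C4–C5 and C2–C3 and setting C5. α'-Acyloxylation, hydroxyl-directed epoxidation and side-chain elaboration ending in a singlet-oxygen ene reaction follow.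

Key step: step 2

Remark: C1–C6 in the discussion are the cyclohexenone positions defined above (systematic names use their own numbering); the carbinol centre formed in step 10 is left uncontrolled because step 12 removes it.

**Step 1**
Reactants: 1 ethyl vinyl ketone (pent-1-en-3-one); 2 4-(benzyloxy)but-1-ene
Product: 3 (E)-7-(benzyloxy)hept-4-en-3-one
Conditions: second-generation Hoveyda–Grubbs catalyst (3 mol %), 1 (3 equiv), CH2Cl2, 40 °C
Reagents that add atoms: none
Why: Olefin cross-metathesis of a terminal alkene with an electron-poor vinyl ketone should give the (E)-cross product selectively, with ethene as the only by-product.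

**Step 2**
Reactants: 3 (E)-7-(benzyloxy)hept-4-en-3-one; 4 (E)-2-(2-ethoxyvinyl)-4,4,5,5-tetramethyl-1,3,2-dioxaborolane
Product: 7 (5S)-5-[2-(benzyloxy)ethyl]-2-methylcyclohex-2-en-1-one, via enol ether adduct 5 (not isolated), via keto aldehyde 6 (not isolated)
Conditions: [Rh(cod)Cl]2 (2.5 mol %), (R)-BINAP (5.5 mol %), aq KOH (0.2 equiv), 1,4-dioxane/H2O 10:1, 60 °C; then 2 M aq HCl, THF, 50 °C
Reagents that add atoms: none
Why: A hydroxo-rhodium/(R)-BINAP complex takes up the alkenyl group of 4 by transmetallation, carbometallates the (E)-enone 3 in a 1,4 sense and is released by protonolysis of the oxa-π-allyl rhodium to give enol ether 5 (new C4–C5 bond); aqueous acid then hydrolyses the enol ether to aldehyde 6, whose ketone enolises toward C2, adds to the aldehyde and loses water (new C2–C3 bond, which becomes the enone C=C). The closest known reaction types are the Hayashi–Miyaura asymmetric conjugate addition of alkenylboron reagents to acyclic enones and the aldol-condensation half of a Robinson annulation. The ring closes in a 6-(enolendo)-exo-trig aldol mode, the only one open to 6, since every other enol–carbonyl pairing would give a four-membered ring. The one new stereocentre, C5, is set by the catalyst: on the usual α-face model for (E)-enones the (R)-BINAP complex should give (S)-5, and C5 cannot enolise afterwards. The step needs 1,4- rather than 1,2-addition, which rhodium alkenyls give with enones, and a side-chain ether that survives base and dilute acid, which the benzyl ether does.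

**Step 3**
Reactants: 7 (5S)-5-[2-(benzyloxy)ethyl]-2-methylcyclohex-2-en-1-one; 8 3-methylbutanoic acid
Product: 9 (1S,6S)-6-[2-(benzyloxy)ethyl]-3-methyl-2-oxocyclohex-3-en-1-yl 3-methylbutanoate (ester trans to the C5 side chain)
Conditions: Mn(OAc)3·2H2O (3 equiv), 8 (10 equiv), benzene, reflux (Dean–Stark)
Reagents that add atoms: none
Why: Mn(OAc)3-mediated α'-acyloxylation of enones (carboxylate exchange on manganese, then carboxylate transfer to the α'-enolate position) oxidises only C6, and because C6 stays epimerisable the ester should settle trans (diequatorial) to the C5 substituent.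

**Step 4**
Reactants: 9 (1S,6S)-6-[2-(benzyloxy)ethyl]-3-methyl-2-oxocyclohex-3-en-1-yl 3-methylbutanoate
Product: 10 (1S,2S,6S)-6-[2-(benzyloxy)ethyl]-2-hydroxy-3-methylcyclohex-3-en-1-yl 3-methylbutanoate (hydroxyl cis to the side chain, trans to the ester)
Conditions: NaBH4, CeCl3·7H2O, MeOH, −78 °C
Reagents that add atoms: none
Why: Luche 1,2-reduction with axial hydride delivery to the half-chair bearing both substituents equatorial should give the equatorial C1 alcohol, cis to the C5 chain as in the carvone to cis-carveol reduction, and leaves the ester untouched.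

**Step 5**
Reactants: 10 (1S,2S,6S)-6-[2-(benzyloxy)ethyl]-2-hydroxy-3-methylcyclohex-3-en-1-yl 3-methylbutanoate
Product: 11 (1R,2R,3S,4R,6S)-4-[2-(benzyloxy)ethyl]-2-hydroxy-1-methyl-7-oxabicyclo[4.1.0]heptan-3-yl 3-methylbutanoate (epoxide cis to the hydroxyl and to the side chain)
Conditions: VO(acac)2 (5 mol %), tBuOOH (in decane), CH2Cl2, 0 °C to rt
Reagents that add atoms: tert-butyl hydroperoxide, CC(C)(C)OO
Why: Hydroxyl-directed vanadium-catalysed epoxidation delivers oxygen syn to the allylic C1 hydroxyl, which places the epoxide cis to the C5 chain and trans to the ester, the face that a Weitz–Scheffer epoxidation of the enone would not give.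

**Step 6**
Reactants: 11 (1R,2R,3S,4R,6S)-4-[2-(benzyloxy)ethyl]-2-hydroxy-1-methyl-7-oxabicyclo[4.1.0]heptan-3-yl 3-methylbutanoate
Product: 12 (1R,2R,3S,4R,6S)-2-hydroxy-4-(2-hydroxyethyl)-1-methyl-7-oxabicyclo[4.1.0]heptan-3-yl 3-methylbutanoate
Conditions: H2 (1 atm), 10% Pd/C, EtOAc, rt
Reagents that add atoms: none
Why: Hydrogenolysis removes the benzyl ether under neutral conditions that a non-benzylic trisubstituted epoxide and the ester should survive.

**Step 7**
Reactants: 12 (1R,2R,3S,4R,6S)-2-hydroxy-4-(2-hydroxyethyl)-1-methyl-7-oxabicyclo[4.1.0]heptan-3-yl 3-methylbutanoate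
Product: 13 (1S,3S,4S,6S)-1-methyl-2-oxo-4-(2-oxoethyl)-7-oxabicyclo[4.1.0]heptan-3-yl 3-methylbutanoate
Conditions: Dess–Martin periodinane (3 equiv), CH2Cl2, 0 °C to rt
Reagents that add atoms: none
Why: Dess–Martin oxidation converts the secondary alcohol to the epoxy ketone and the primary alcohol to the aldehyde in one operation, without opening the epoxide or cleaving the ester.

**Step 8**
Reactants: 13 (1S,3S,4S,6S)-1-methyl-2-oxo-4-(2-oxoethyl)-7-oxabicyclo[4.1.0]heptan-3-yl 3-methylbutanoate; 14 formaldehyde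
Product: 15 (1S,3S,4S,6S)-1-methyl-2-oxo-4-(3-oxoprop-1-en-2-yl)-7-oxabicyclo[4.1.0]heptan-3-yl 3-methylbutanoate
Conditions: 37% aq HCHO, pyrrolidine (10 mol %), propanoic acid (10 mol %), iPrOH, 45 °C
Reagents that add atoms: none
Why: Amine-catalysed Mannich condensation/elimination (α-methylenation of aldehydes) acts only at the aldehyde α-CH2, and no intramolecular aldol can compete because it would form a four-membered ring.

**Step 9**
Reactants: 15 (1S,3S,4S,6S)-1-methyl-2-oxo-4-(3-oxoprop-1-en-2-yl)-7-oxabicyclo[4.1.0]heptan-3-yl 3-methylbutanoate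
Product: 16 (1S,3S,4R,6S)-4-[(2R)-2-formyloxiran-2-yl]-1-methyl-2-oxo-7-oxabicyclo[4.1.0]heptan-3-yl 3-methylbutanoate
Conditions: 35% aq H2O2, 2-[diphenyl(trimethylsilyloxy)methyl]pyrrolidine (10 mol %, the enantiomer that delivers 16), CH2Cl2, rt
Reagents that add atoms: hydrogen peroxide, OO
Why: Amine-catalysed asymmetric epoxidation of α-substituted acroleins (iminium conjugate addition of H2O2, then epoxide closure from the enamine) should close on the enamine face away from the diphenyl(silyloxy)methyl group, the amine of the appropriate handedness giving the (R) quaternary centre under catalyst control while the ring ketone is not activated.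

**Step 10**
Reactants: 16 (1S,3S,4R,6S)-4-[(2R)-2-formyloxiran-2-yl]-1-methyl-2-oxo-7-oxabicyclo[4.1.0]heptan-3-yl 3-methylbutanoate; 17 2-allyl-4,4,5,5-tetramethyl-1,3,2-dioxaborolane
Product: 18 (1S,3S,4R,6S)-4-[(2R)-2-(1-hydroxybut-3-en-1-yl)oxiran-2-yl]-1-methyl-2-oxo-7-oxabicyclo[4.1.0]heptan-3-yl 3-methylbutanoate (both carbinol epimers)
Conditions: 17 (1.5 equiv), CH2Cl2, rt; pH 7 aqueous work-up
Reagents that add atoms: none
Why: Uncatalysed allylboration through a six-membered chair transition state is selective for the aldehyde over the ketone, ester and epoxides, and the configuration of the new carbinol is irrelevant.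

**Step 11**
Reactants: 18 (1S,3S,4R,6S)-4-[(2R)-2-(1-hydroxybut-3-en-1-yl)oxiran-2-yl]-1-methyl-2-oxo-7-oxabicyclo[4.1.0]heptan-3-yl 3-methylbutanoate; 19 2-methylbut-2-ene
Product: 20 (1S,3S,4R,6S)-4-[(2R)-2-(1-hydroxy-4-methylpent-3-en-1-yl)oxiran-2-yl]-1-methyl-2-oxo-7-oxabicyclo[4.1.0]heptan-3-yl 3-methylbutanoate
Conditions: second-generation Grubbs catalyst (5 mol %), 19 (excess), CH2Cl2, 40 °C
Reagents that add atoms: none
Why: Cross-metathesis with 2-methylbut-2-ene turns the only alkene of 18, the terminal vinyl group, into the prenyl group with loss of propene.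

**Step 12**
Reactants: 20 (1S,3S,4R,6S)-4-[(2R)-2-(1-hydroxy-4-methylpent-3-en-1-yl)oxiran-2-yl]-1-methyl-2-oxo-7-oxabicyclo[4.1.0]heptan-3-yl 3-methylbutanoate
Product: 21 (1S,3S,4R,6S)-1-methyl-4-[(2R)-2-(4-methylpent-3-enoyl)oxiran-2-yl]-2-oxo-7-oxabicyclo[4.1.0]heptan-3-yl 3-methylbutanoate
Conditions: Dess–Martin periodinane (1.5 equiv), CH2Cl2, 0 °C
Reagents that add atoms: none
Why: Dess–Martin oxidation gives the β,γ-unsaturated ketone under neutral conditions that should not move the alkene into conjugation.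

**Step 13**
Reactants: 21 (1S,3S,4R,6S)-1-methyl-4-[(2R)-2-(4-methylpent-3-enoyl)oxiran-2-yl]-2-oxo-7-oxabicyclo[4.1.0]heptan-3-yl 3-methylbutanoate
Product: 22 (1S,3S,4R,6S)-4-{(2R)-2-[(2E)-4-hydroperoxy-4-methylpent-2-enoyl]oxiran-2-yl}-1-methyl-2-oxo-7-oxabicyclo[4.1.0]heptan-3-yl 3-methylbutanoate (CNP0131119.1)
Conditions: O2, tetraphenylporphyrin (cat.), visible light, CH2Cl2, 0 °C
Reagents that add atoms: dioxygen, O=O
Why: Schenck ene reaction of singlet oxygen with the trisubstituted alkene, with hydrogen abstraction from the CH2 flanked by ketone and alkene, should give the tertiary hydroperoxide and the conjugated (E)-enone without creating a stereocentre or touching the epoxides.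

**Compound list**
1 | ethyl vinyl ketone (pent-1-en-3-one) | C=CC(=O)CC | starting material
2 | 4-(benzyloxy)but-1-ene | C=CCCOCc1ccccc1 | starting material
3 | (E)-7-(benzyloxy)hept-4-en-3-one | CCC(=O)/C=C/CCOCc1ccccc1 | intermediate
4 | (E)-2-(2-ethoxyvinyl)-4,4,5,5-tetramethyl-1,3,2-dioxaborolane | CCO/C=C/B1OC(C)(C)C(C)(C)O1 | starting material
5 | (5S,6E)-5-[2-(benzyloxy)ethyl]-7-ethoxyhept-6-en-3-one | CCC(=O)C[C@@H](/C=C/OCC)CCOCc1ccccc1 | intermediate
6 | (3R)-3-[2-(benzyloxy)ethyl]-5-oxoheptanal | CCC(=O)C[C@@H](CC=O)CCOCc1ccccc1 | intermediate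
7 | (5S)-5-[2-(benzyloxy)ethyl]-2-methylcyclohex-2-en-1-one | CC1=CC[C@@H](CCOCc2ccccc2)CC1=O | intermediate
8 | 3-methylbutanoic acid | CC(C)CC(=O)O | starting material
9 | (1S,6S)-6-[2-(benzyloxy)ethyl]-3-methyl-2-oxocyclohex-3-en-1-yl 3-methylbutanoate | CC(C)CC(=O)O[C@@H]1C(=O)C(C)=CC[C@H]1CCOCc1ccccc1 | intermediate
10 | (1S,2S,6S)-6-[2-(benzyloxy)ethyl]-2-hydroxy-3-methylcyclohex-3-en-1-yl 3-methylbutanoate | CC(C)CC(=O)O[C@@H]1[C@@H](O)C(C)=CC[C@H]1CCOCc1ccccc1 | intermediate
11 | (1R,2R,3S,4R,6S)-4-[2-(benzyloxy)ethyl]-2-hydroxy-1-methyl-7-oxabicyclo[4.1.0]heptan-3-yl 3-methylbutanoate | CC(C)CC(=O)O[C@@H]1[C@@H](O)[C@@]2(C)O[C@H]2C[C@H]1CCOCc1ccccc1 | intermediate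
12 | (1R,2R,3S,4R,6S)-2-hydroxy-4-(2-hydroxyethyl)-1-methyl-7-oxabicyclo[4.1.0]heptan-3-yl 3-methylbutanoate | CC(C)CC(=O)O[C@@H]1[C@@H](O)[C@@]2(C)O[C@H]2C[C@H]1CCO | intermediate
13 | (1S,3S,4S,6S)-1-methyl-2-oxo-4-(2-oxoethyl)-7-oxabicyclo[4.1.0]heptan-3-yl 3-methylbutanoate | CC(C)CC(=O)O[C@@H]1C(=O)[C@@]2(C)O[C@H]2C[C@H]1CC=O | intermediate
14 | formaldehyde | C=O | starting material
15 | (1S,3S,4S,6S)-1-methyl-2-oxo-4-(3-oxoprop-1-en-2-yl)-7-oxabicyclo[4.1.0]heptan-3-yl 3-methylbutanoate | CC(C)CC(=O)O[C@@H]1C(=O)[C@@]2(C)O[C@H]2C[C@H]1C(=C)C=O | intermediate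
16 | (1S,3S,4R,6S)-4-[(2R)-2-formyloxiran-2-yl]-1-methyl-2-oxo-7-oxabicyclo[4.1.0]heptan-3-yl 3-methylbutanoate | CC(C)CC(=O)O[C@@H]1C(=O)[C@@]2(C)O[C@H]2C[C@H]1[C@]1(C=O)CO1 | intermediate
17 | 2-allyl-4,4,5,5-tetramethyl-1,3,2-dioxaborolane | C=CCB1OC(C)(C)C(C)(C)O1 | starting material
18 | (1S,3S,4R,6S)-4-[(2R)-2-(1-hydroxybut-3-en-1-yl)oxiran-2-yl]-1-methyl-2-oxo-7-oxabicyclo[4.1.0]heptan-3-yl 3-methylbutanoate (carbinol epimers) | CC(C)CC(=O)O[C@@H]1C(=O)[C@@]2(C)O[C@H]2C[C@H]1[C@]1(C(O)CC=C)CO1 | intermediate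
19 | 2-methylbut-2-ene | CC=C(C)C | starting material
20 | (1S,3S,4R,6S)-4-[(2R)-2-(1-hydroxy-4-methylpent-3-en-1-yl)oxiran-2-yl]-1-methyl-2-oxo-7-oxabicyclo[4.1.0]heptan-3-yl 3-methylbutanoate (carbinol epimers) | CC(C)CC(=O)O[C@@H]1C(=O)[C@@]2(C)O[C@H]2C[C@H]1[C@]1(C(O)CC=C(C)C)CO1 | intermediate
21 | (1S,3S,4R,6S)-1-methyl-4-[(2R)-2-(4-methylpent-3-enoyl)oxiran-2-yl]-2-oxo-7-oxabicyclo[4.1.0]heptan-3-yl 3-methylbutanoate | CC(C)CC(=O)O[C@@H]1C(=O)[C@@]2(C)O[C@H]2C[C@H]1[C@]1(C(=O)CC=C(C)C)CO1 | intermediate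
22 | (1S,3S,4R,6S)-4-{(2R)-2-[(2E)-4-hydroperoxy-4-methylpent-2-enoyl]oxiran-2-yl}-1-methyl-2-oxo-7-oxabicyclo[4.1.0]heptan-3-yl 3-methylbutanoate | CC(C)CC(=O)O[C@@H]1C(=O)[C@@]2(C)O[C@H]2C[C@H]1[C@]1(C(=O)/C=C/C(C)(C)OO)CO1 | target

**Step count and risks**
Total step count: 13. Longest linear sequence: 13.

Three steps most likely to fail:

1. Step 2 (key step). The electron-rich alkoxyvinylboronate may protodeboronate or transmetallate slowly, so that the conjugate addition stalls or loses enantioselectivity. Fallback: starting from 3, the same rhodium/(R)-BINAP system is used with potassium vinyltrifluoroborate, a robust alkenyl donor, to give (5S)-7-(benzyloxy)-5-vinylheptan-3-one F1. An aldehyde-selective Wacker oxidation (PdCl2(PhCN)2, CuCl2, AgNO2, O2, tBuOH/MeNO2) then converts the vinyl group into the aldehyde 6, which is isolated and cyclised with p-TsOH in toluene to rejoin the route at 7.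

2. Step 9. Facial selectivity of the epoxide ring closure may be poor if the catalyst and the neighbouring C5 stereocentre are mismatched, and the reactive acrolein may be lost by amine addition. Fallback: starting from 15, NaBH(OAc)3 reduces only the aldehyde to (1S,3S,4S,6S)-4-(3-hydroxyprop-1-en-2-yl)-1-methyl-2-oxo-7-oxabicyclo[4.1.0]heptan-3-yl 3-methylbutanoate F2. A Sharpless asymmetric epoxidation (Ti(OiPr)4, L-(+)-diethyl tartrate, tBuOOH, 4 Å sieves, −20 °C) should then give (1S,3S,4R,6S)-4-[(2S)-2-(hydroxymethyl)oxiran-2-yl]-1-methyl-2-oxo-7-oxabicyclo[4.1.0]heptan-3-yl 3-methylbutanoate F3, and Dess–Martin oxidation returns to 16.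

3. Step 13. Regioselectivity of the ene reaction may be poor, with hydrogen abstraction from a methyl group giving the secondary allylic hydroperoxide. Fallback: starting from 21, a radical-chain autoxidation with triplet oxygen (O2, catalytic N-hydroxyphthalimide, MeCN, 40 °C) abstracts the doubly activated hydrogen between ketone and alkene and should trap the delocalised radical at its tertiary terminus, leading directly to 22; no new compound is made (F0).

**Further compounds**
F1 | step 2 | (5S)-7-(benzyloxy)-5-vinylheptan-3-one | CCC(=O)C[C@@H](C=C)CCOCc1ccccc1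
F2 | step 9 | (1S,3S,4S,6S)-4-(3-hydroxyprop-1-en-2-yl)-1-methyl-2-oxo-7-oxabicyclo[4.1.0]heptan-3-yl 3-methylbutanoate | CC(C)CC(=O)O[C@@H]1C(=O)[C@@]2(C)O[C@H]2C[C@H]1C(=C)CO
F3 | step 9 | (1S,3S,4R,6S)-4-[(2S)-2-(hydroxymethyl)oxiran-2-yl]-1-methyl-2-oxo-7-oxabicyclo[4.1.0]heptan-3-yl 3-methylbutanoate | CC(C)CC(=O)O[C@@H]1C(=O)[C@@]2(C)O[C@H]2C[C@H]1[C@]1(CO)CO1
F0 | step 13 | none | none
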